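**Retrosynthetic overview**
1. Cut the inter-ring CH2–C(dienone) bond. This gives the ortho-quinone methide of aspidinol (CH2 from Eschenmoser's salt) and acetylfilicinic acid. No ring is formed at this stage.
2. The aromatic ring comes from a C6→C1 Claisen closure (the type III polyketide-synthase fold) of a linear, butyryl-primed tetraketide methyl ester. This ester already carries the C2-methyl and the C3-O-methyl. It is unmasked in the flask from a 6-(2-oxopentyl)-4-methoxy-3-methyl-2-pyrone, built from 4-methoxy-6-methyl-2-pyrone, MeI and methyl butanoate.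
3. The dienone ring comes from the same C6→C1 Claisen closure of methyl 2,2-dimethyl-3,5,7-trioxooctanoate. That chain is assembled in the same flask from acetylacetone dianion and dimethyl dimethylmalonate.
4. Ring order: aromatic ring (step 2) and dienone ring (step 3) in parallel branches, then union (step 4).

Assumption: the target has no stereogenic element (the sp3 ring carbon carries two methyls), so it is achiral and there is no enantiomer to select; the SMILES shows one tautomer of a fast enol equilibrium.

**Step 1**
Reactants: 1 4-methoxy-6-methyl-2H-pyran-2-one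
Product: 3 4-methoxy-3,6-dimethyl-2H-pyran-2-one, via 3-lithiopyrone 2 (not isolated)
Conditions: n-BuLi (1.05 equiv), THF, −78 °C, 30 min; MeI (1.5 equiv), −78 → −20 °C; aq NH4Cl
Reagents that add atoms: iodomethane, CI; n-butyllithium, [Li]CCCC (supplies only the Li of intermediate 2)
Why: Kinetic directed lithiation takes the C3–H flanked by the lactone C=O and the OMe, at −78 °C the vinyl-lithium does not equilibrate to the 6-CH2Li isomer, SN2 methylation follows, and no stereocentre is formed.

**Step 2**
Reactants: 3 4-methoxy-3,6-dimethyl-2H-pyran-2-one; 4 methyl butanoate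
Product: 8 aspidinol [1-(2,6-dihydroxy-4-methoxy-3-methylphenyl)butan-1-one], via lithiomethylpyrone 5 (not isolated), via ketopyrone 6 (not isolated), via open-chain tetraketide ester 7 (not isolated)
Conditions: LDA (2.2 equiv, commercial solution), THF, −78 °C, 45 min; 4 (1.2 equiv), −78 → 0 °C, 2 h; then Mg(OMe)2 (3 equiv, 7 wt% in MeOH), reflux, 16 h; 1 M HCl
Reagents that add atoms: lithium diisopropylamide, [Li]N(C(C)C)C(C)C (supplies only the Li of intermediate 5); magnesium methoxide, C[O-].C[O-].[Mg+2] (supplies only the ester OMe of intermediate 7, which leaves again on ring closure)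
Why: Proposed new method: a one-flask sequence of vinylogous (lateral) Claisen acylation of 5 (C3 is blocked, and the second equivalent of base takes up the acidic CH2 of 6), methoxide opening of the lactone to (E)-ester 7 with ester and chain held cis, and Dieckmann-type C6→C1 Claisen closure, in which the C2 carbon is a fully substituted enol-ether carbon so the rival C2→C7 aldol fold cannot aromatise, all methoxide exchanges are degenerate, relactonisation and 4-pyrone formation are reversible, and the Mg-chelated aromatic phenolate is the irreversible sink that places OMe para to the butyryl group; the closest known reaction types are ester acylation of lithiated 6-methyl-4-methoxy-2-pyrones, Mg(OMe)2-induced recyclisation of 6-acylmethyl-2-pyrones and base cyclisation of 3,5,7-trioxo esters to acylphloroglucinols; no stereocentre is formed.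

**Step 3**
Reactants: 9 pentane-2,4-dione (acetylacetone); 10 dimethyl 2,2-dimethylpropanedioate
Product: 13 acetylfilicinic acid (2-acetyl-3,5-dihydroxy-4,4-dimethylcyclohexa-2,5-dien-1-one), via dilithio acetylacetone dianion 11 (not isolated), via linear tetraketide ester 12 (not isolated)
Conditions: LDA (3.2 equiv, commercial solution), THF, 0 °C, 30 min; 10 (1.0 equiv), −78 °C → rt, then reflux, 3 h; 2 M HCl
Reagents that add atoms: lithium diisopropylamide, [Li]N(C(C)C)C(C)C (supplies only the Li of intermediate 11)
Why: Proposed new method: the terminal carbanion of 11 acylates one ester of the non-enolisable diester 10 (γ-acylation of a β-diketone dianion), and the C6 enolate of the resulting tetraketide 12 closes onto the remaining C1 ester (Dieckmann/Claisen, C6→C1), helped by the gem-dimethyl effect, with 4- and 8-membered closures excluded, any O-acylated enol lactone reopened by the liberated methoxide, and the doubly deprotonated β-triketone as the thermodynamic sink; the closest known reaction types are ester acylation of acetylacetone dianion and base cyclisation of 3,5,7-trioxo esters; the CMe2 carbon is not stereogenic.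

**Step 4**
Reactants: 8 aspidinol; 13 acetylfilicinic acid
Product: 16 2-acetyl-6-[(3-butanoyl-2,4-dihydroxy-6-methoxy-5-methylphenyl)methyl]-3,5-dihydroxy-4,4-dimethylcyclohexa-2,5-dien-1-one (target), via Mannich base 14 (not isolated), via ortho-quinone methide 15 (not isolated)
Conditions: 8, CH2=NMe2+ I− (1.0 equiv), NaOAc (1.1 equiv), MeCN, rt → 40 °C, 3 h; then 13 (1.1 equiv), 70 °C, 6 h; 0.5 M HCl
Reagents that add atoms: N,N-dimethylmethyleneiminium iodide (Eschenmoser's salt), C=[N+](C)C.[I-]
Why: Mannich aminomethylation occurs at the only free aromatic CH of 8, thermal loss of Me2NH gives ortho-quinone methide 15, and Michael addition of the strongly nucleophilic vinylogous acid 13 through its only free ring carbon rearomatises the ring, while the exact one equivalent of CH2 donor and the acetate buffer (no alkali) suppress homodimers and methylene scrambling; no stereocentre is formed.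

**Compound list**
1 | 4-methoxy-6-methyl-2H-pyran-2-one | CC1=CC(OC)=CC(=O)O1 | starting material
2 | 3-lithio-4-methoxy-6-methyl-2H-pyran-2-one | [Li]C1=C(OC)C=C(C)OC1=O | intermediate (not isolated)
3 | 4-methoxy-3,6-dimethyl-2H-pyran-2-one | CC1=CC(OC)=C(C)C(=O)O1 | intermediate
4 | methyl butanoate | CCCC(=O)OC | starting material
5 | 6-(lithiomethyl)-4-methoxy-3-methyl-2H-pyran-2-one | [Li]CC1=CC(OC)=C(C)C(=O)O1 | intermediate (not isolated)
6 | 4-methoxy-3-methyl-6-(2-oxopentyl)-2H-pyran-2-one | CCCC(=O)CC1=CC(OC)=C(C)C(=O)O1 | intermediate (not isolated)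
7 | methyl (2E)-3-methoxy-2-methyl-5,7-dioxodec-2-enoate | COC(=O)/C(C)=C(/OC)CC(=O)CC(=O)CCC | intermediate (not isolated)
8 | aspidinol, 1-(2,6-dihydroxy-4-methoxy-3-methylphenyl)butan-1-one | CCCC(=O)c1c(O)c(C)c(OC)cc1O | intermediate
9 | pentane-2,4-dione | CC(=O)CC(C)=O | starting material
10 | dimethyl 2,2-dimethylpropanedioate | COC(=O)C(C)(C)C(=O)OC | starting material
11 | dilithio dianion of pentane-2,4-dione (bis-enolate, geometry not defined) | C=C(O[Li])C=C(C)O[Li] | intermediate (not isolated)
12 | methyl 2,2-dimethyl-3,5,7-trioxooctanoate | COC(=O)C(C)(C)C(=O)CC(=O)CC(C)=O | intermediate (not isolated)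
13 | acetylfilicinic acid, 2-acetyl-3,5-dihydroxy-4,4-dimethylcyclohexa-2,5-dien-1-one | CC(=O)C1=C(O)C(C)(C)C(O)=CC1=O | intermediate
14 | 1-{3-[(dimethylamino)methyl]-2,6-dihydroxy-4-methoxy-5-methylphenyl}butan-1-one | CCCC(=O)c1c(O)c(C)c(OC)c(CN(C)C)c1O | intermediate (not isolated)
15 | 2-butanoyl-3-hydroxy-5-methoxy-4-methyl-6-methylidenecyclohexa-2,4-dien-1-one | C=C1C(=O)C(C(=O)CCC)=C(O)C(C)=C1OC | intermediate (not isolated)
16 | 2-acetyl-6-[(3-butanoyl-2,4-dihydroxy-6-methoxy-5-methylphenyl)methyl]-3,5-dihydroxy-4,4-dimethylcyclohexa-2,5-dien-1-one (achiral) | CCCC(=O)c1c(O)c(C)c(OC)c(CC2=C(O)C(C)(C)C(O)=C(C(C)=O)C2=O)c1O | target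

**Count**
- Total steps: 4.
- Longest linear sequence: 3 steps (1 → 3 → 8 → 16). Step 3 is a parallel one-step branch.

**Three steps most likely to fail**

Step 2.
- Risks: LDA may enolise 4 and limit conversion. The delocalised enolate of 6 may resist methoxide attack. The vinylogous-carbonate ester of 7 is a weak acyl acceptor.
- Fallback: it sets out from 3 and comes back at 7, hence 8. It reverses the order of events. The pyrone 3, which has no deactivating side-chain enolate yet, is opened alone with Mg(OMe)2 in MeOH, and cold, mildly acidic work-up gives isolated methyl (2E)-3-methoxy-2-methyl-5-oxohex-2-enoate F1. F1 is doubly deprotonated with LDA in THF to its dilithio dianion F2. F2 is acylated at its terminal carbon with 4. This delivers 7 as a polyanion in an aprotic medium, where the more nucleophilic C6 carbanion closes to 8 on warming.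

Step 3.
- Risks: attack on the α-quaternary ester may be slow. A second dianion may acylate the other ester. The reaction may stall at open-chain or lactone material.
- Fallback: it sets out from 9 and comes back at 12, hence 13. It replaces the dianion/ester pair with a neutral bis-nucleophile and an acid chloride. Compound 9 is bis-silylated (TMSOTf, Et3N, Et2O, 0 °C) to 2,4-bis(trimethylsilyloxy)penta-1,3-diene F3. F3 is cyclised with dimethylmalonyl dichloride (cat. TMSOTf, CH2Cl2, −78 °C → rt; [3+3] of a 1,3-bis(silyl enol ether) with a diacid dichloride). This gives the enol lactone 3,3-dimethyl-6-(2-oxopropyl)-2H-pyran-2,4(3H)-dione F4. NaOMe in MeOH opens F4 to 12, which closes to 13.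

Step 4.
- Risks: incomplete aminomethylation of the acyl-deactivated ring of 8. Retro-Mannich or retro-Michael transfer of the CH2 group would give the two homodimers (methylenebis-aspidinol and the albaspidin-type dimer of 13).
- Fallback: it sets out from 13 and comes back at 16. It swaps the electrophile and nucleophile roles. Compound 13 reacts with Eschenmoser's salt (CH2Cl2, rt) to give the crystalline, isolable zwitterionic Mannich base 2-acetyl-6-[(dimethylamino)methyl]-3,5-dihydroxy-4,4-dimethylcyclohexa-2,5-dien-1-one F5. Warming F5 with 8 (1.5 equiv) in dioxane–AcOH releases the enetrione 2-acetyl-3-hydroxy-4,4-dimethyl-6-methylidenecyclohex-2-ene-1,5-dione F6. F6 alkylates the free aromatic CH of 8 (Friedel–Crafts-type Michael addition) to give 16.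

**Further compounds**
F1 | step 2 | methyl (2E)-3-methoxy-2-methyl-5-oxohex-2-enoate | COC(=O)/C(C)=C(/OC)CC(C)=O
F2 | step 2 | dilithio dianion of F1 (bis-enolate, geometry not defined) | COC(O[Li])=C(C)C(OC)=CC(=C)O[Li]
F3 | step 3 | 2,4-bis(trimethylsilyloxy)penta-1,3-diene (E/Z mixture) | C=C(O[Si](C)(C)C)C=C(C)O[Si](C)(C)C
F4 | step 3 | 3,3-dimethyl-6-(2-oxopropyl)-2H-pyran-2,4(3H)-dione | CC(=O)CC1=CC(=O)C(C)(C)C(=O)O1
F5 | step 4 | 2-acetyl-6-[(dimethylamino)methyl]-3,5-dihydroxy-4,4-dimethylcyclohexa-2,5-dien-1-one | CC(=O)C1=C(O)C(C)(C)C(O)=C(CN(C)C)C1=O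
F6 | step 4 | 2-acetyl-3-hydroxy-4,4-dimethyl-6-methylidenecyclohex-2-ene-1,5-dione | C=C1C(=O)C(C(C)=O)=C(O)C(C)(C)C1=O
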